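The route cuts ring C of unit 2 (the C6-linked flavone) at C8a–O1, C4a–C4 and O1–C2. In ring A of that unit, C8a (bearing O1) and C4a (bearing the C4 carbonyl) are neighbours, and the C5 oxygen next to C4a polarises an aryne drawn across C4a–C8a. Fluoride turns an ortho-silyl aryl triflate, which already carries the complete unit 1 flavone at the future C6, into that aryne. The aryne inserts into the acyl C–O bond of 3-[4-(benzyloxy)phenyl]propiolic acid and the pyranone closes in the same flask. All organolithium chemistry is finished before the chromone of unit 1 is attached.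

Key step: step 10

Assumption: the target SMILES fixes no configuration at the C6–C8 biaryl axis, so every biaryl compound is made and carried as the racemic mixture of atropisomers; 3,5-bis(benzyloxy)phenol is taken as purchased.

Step 1
Reactants: 1 apigenin
Product: 2 genkwanin (5-hydroxy-2-(4-hydroxyphenyl)-7-methoxy-4H-chromen-4-one)
Conditions: MeI (1.05 equiv), K2CO3 (1.0 equiv), DMF, rt
Reagents that add atoms: iodomethane, CI
Why: Williamson ether synthesis in which the 7-OH, para to the C4 carbonyl and the most acidic phenol of apigenin, is ionised and methylated first while the 5-OH stays locked in its hydrogen bond to the carbonyl.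

Step 2
Reactants: 2 genkwanin
Product: 3 5-(benzyloxy)-2-[4-(benzyloxy)phenyl]-7-methoxy-4H-chromen-4-one
Conditions: BnBr (3 equiv), K2CO3, DMF, 80 °C
Reagents that add atoms: benzyl bromide, BrCc1ccccc1
Why: Williamson ether synthesis; the free 4'-OH reacts readily and heating in DMF with excess benzyl bromide should also alkylate the chelated 5-OH.

Step 3
Reactants: 3 5-(benzyloxy)-2-[4-(benzyloxy)phenyl]-7-methoxy-4H-chromen-4-one
Product: 4 5-(benzyloxy)-2-[4-(benzyloxy)phenyl]-8-iodo-7-methoxy-4H-chromen-4-one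
Conditions: I2, CF3CO2Ag, CH2Cl2, 0 °C → rt
Reagents that add atoms: iodine, II
Why: Electrophilic aromatic iodination of ring A, which with O5 alkylated should occur at C8 (ortho to O1 and O7, para to O5) because C6 is shielded between the benzyloxy and methoxy groups and ring B is deactivated by conjugation with the chromone.

Step 4
Reactants: 5 3,5-bis(benzyloxy)phenol
Product: 6 3,5-bis(benzyloxy)-2-bromophenol
Conditions: NBS (1.0 equiv), CH2Cl2, −78 °C → rt
Reagents that add atoms: N-bromosuccinimide, O=C1CCC(=O)N1Br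
Why: Electrophilic aromatic bromination in which one equivalent of NBS at low temperature should take the position ortho to the free OH and para to a benzyloxy group, the site between the two benzyloxy groups being the more hindered.

Step 5
Reactants: 6 3,5-bis(benzyloxy)-2-bromophenol
Product: 10 [3,5-bis(benzyloxy)-2-(trimethylsilyl)phenoxy]tri(propan-2-yl)silane, via O-trimethylsilyl ether 7 (not isolated), via aryllithium 8 (not isolated), via lithium phenoxide 9 (not isolated)
Conditions: HMDS, THF, 65 °C, then evaporation; n-BuLi, THF, −78 °C → rt; TIPSOTf, −78 °C → rt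
Reagents that add atoms: hexamethyldisilazane, C[Si](C)(C)N[Si](C)(C)C; triisopropylsilyl trifluoromethanesulfonate, CC(C)[Si](OS(=O)(=O)C(F)(F)F)(C(C)C)C(C)C
Why: O-silylation, bromine–lithium exchange and the 1,3 O-to-C silyl shift of a retro-Brook rearrangement should move the trimethylsilyl group onto the former C–Br carbon, and the lithium phenoxide released is capped in the same flask as its bulky silyl ether; the exchange at −78 °C is far faster than any attack on the benzyl ethers.

Step 6
Reactants: 10 [3,5-bis(benzyloxy)-2-(trimethylsilyl)phenoxy]tri(propan-2-yl)silane (1.5 equiv); 4 5-(benzyloxy)-2-[4-(benzyloxy)phenyl]-8-iodo-7-methoxy-4H-chromen-4-one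
Product: 13 5-(benzyloxy)-2-[4-(benzyloxy)phenyl]-8-{2,6-bis(benzyloxy)-3-(trimethylsilyl)-4-[tri(propan-2-yl)silyloxy]phenyl}-7-methoxy-4H-chromen-4-one, via aryllithium 11 (not isolated), via arylzinc chloride 12 (not isolated)
Conditions: n-BuLi, THF, 0 °C; ZnCl2, 0 °C → rt; then 4, Pd2(dba)3 (cat.), RuPhos (cat.), THF/NMP, 70 °C
Reagents that add atoms: none
Why: Directed ortho-lithiation at the only C–H flanked by two benzyloxy groups (the bulky silyloxy group shields the other one), transmetalation to zinc and Negishi cross-coupling under a dialkylbiarylphosphine catalyst suited to tetra-ortho-substituted biaryls should join the two halves, the arylzinc chloride leaving the chromone carbonyl of 4 untouched and the axis forming as a racemate.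

Step 7
Reactants: 13 the silyl-protected biaryl
Product: 14 5-(benzyloxy)-2-[4-(benzyloxy)phenyl]-8-[2,6-bis(benzyloxy)-4-hydroxy-3-(trimethylsilyl)phenyl]-7-methoxy-4H-chromen-4-one
Conditions: TBAF (1.1 equiv), AcOH (1.1 equiv), THF, 0 °C
Reagents that add atoms: none
Why: Fluoride-mediated silyl ether deprotection, in which the O–Si bond of the aryl silyl ether should cleave far faster than the C–SiMe3 bond of an electron-rich arene, with acetic acid buffering the phenoxide.

Step 8
Reactants: 14 the ortho-silyl phenol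
Product: 15 3,5-bis(benzyloxy)-4-{5-(benzyloxy)-2-[4-(benzyloxy)phenyl]-7-methoxy-4-oxo-4H-chromen-8-yl}-2-(trimethylsilyl)phenyl trifluoromethanesulfonate
Conditions: PhNTf2, DBU, MeCN, rt → 40 °C
Reagents that add atoms: N-phenylbis(trifluoromethanesulfonimide), O=S(=O)(N(c1ccccc1)S(=O)(=O)C(F)(F)F)C(F)(F)F
Why: O-sulfonylation of the phenoxide with a mild triflyl donor that should touch neither the chromone carbonyl nor the C–Si bond, the usual last step in making an ortho-silylaryl triflate.

Step 9
Reactants: 16 propiolic acid; 17 1-(benzyloxy)-4-iodobenzene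
Product: 18 3-[4-(benzyloxy)phenyl]prop-2-ynoic acid
Conditions: Pd(PPh3)4 (cat.), DBU (2.2 equiv), DMSO, rt; then aq. HCl
Reagents that add atoms: none
Why: Copper-free Sonogashira-type coupling of an aryl iodide with the terminal alkyne of propiolic acid, run at room temperature so that the carboxylate should not decarboxylate.

Step 10
Reactants: 15 the ortho-silylaryl triflate; 18 3-[4-(benzyloxy)phenyl]prop-2-ynoic acid (2 equiv)
Product: 21 penta-O-benzyl-7'-O-methylagathisflavone, via aryne 19 (not isolated), via cesium o-acylphenoxide 20 (not isolated)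
Conditions: CsF (5 equiv), THF, 125 °C, sealed tube
Reagents that add atoms: none
Why: Fluoride attack on silicon expels triflate to give the C4a–C8a aryne 19; the cesium carboxylate of 18 adds through oxygen at C8a, the aryl anion left at C4a attacks the neighbouring ester carbonyl, and opening of the four-membered adduct gives the o-acylphenoxide 20, a net insertion of the aryne into the acyl C–O bond. The closest known reaction type is the fluoride-induced intermolecular C–O insertion of arynes into carboxylic acids, which gives o-hydroxyaryl ketones and, with arylpropiolic acids, flavones. Ring C of unit 2 then closes by 6-endo-dig oxa-Michael addition of the C8a phenoxide to the β-carbon of the ynone (O1–C2), the 5-exo-dig aurone mode being disfavoured because it needs attack at the α-carbon. No stereocentre is formed and the biaryl axis stays racemic. The step needs one regiochemistry, oxygen at C8a and acyl at C4a, and the C5 benzyloxy group should secure it by polarising the aryne so that the nucleophile enters at the distal, unhindered C8a while the carbanion develops at C4a next to the inductively stabilising oxygen, as in other 3-alkoxyarynes. The high temperature and the excess of carboxylate should favour acyl transfer over simple protonation of the aryl anion, although an aryne carrying so large a biaryl substituent has not been tried in this reaction.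

Step 11
Reactants: 21 penta-O-benzyl-7'-O-methylagathisflavone
Product: 22 7'-O-methylagathisflavone
Conditions: H2 (1 atm), Pd/C (10 wt % Pd), THF/MeOH, rt
Reagents that add atoms: none
Why: Catalytic hydrogenolysis should cleave the five aryl benzyl ethers while leaving the aryl methyl ether and, if stopped at full debenzylation, the two conjugated chromone C2=C3 bonds.

Compound list
1 | apigenin | O=c1cc(-c2ccc(O)cc2)oc2cc(O)cc(O)c12 | starting material
2 | genkwanin (5-hydroxy-2-(4-hydroxyphenyl)-7-methoxy-4H-chromen-4-one) | COc1cc(O)c2c(=O)cc(-c3ccc(O)cc3)oc2c1 | intermediate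
3 | 5-(benzyloxy)-2-[4-(benzyloxy)phenyl]-7-methoxy-4H-chromen-4-one | COc1cc(OCc2ccccc2)c2c(=O)cc(-c3ccc(OCc4ccccc4)cc3)oc2c1 | intermediate
4 | 5-(benzyloxy)-2-[4-(benzyloxy)phenyl]-8-iodo-7-methoxy-4H-chromen-4-one | COc1cc(OCc2ccccc2)c2c(=O)cc(-c3ccc(OCc4ccccc4)cc3)oc2c1I | intermediate
5 | 3,5-bis(benzyloxy)phenol | Oc1cc(OCc2ccccc2)cc(OCc2ccccc2)c1 | starting material
6 | 3,5-bis(benzyloxy)-2-bromophenol | Oc1cc(OCc2ccccc2)cc(OCc2ccccc2)c1Br | intermediate
7 | [3,5-bis(benzyloxy)-2-bromophenoxy]trimethylsilane | C[Si](C)(C)Oc1cc(OCc2ccccc2)cc(OCc2ccccc2)c1Br | intermediate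
8 | [2,4-bis(benzyloxy)-6-(trimethylsilyloxy)phenyl]lithium | [Li]c1c(O[Si](C)(C)C)cc(OCc2ccccc2)cc1OCc1ccccc1 | intermediate
9 | lithium 3,5-bis(benzyloxy)-2-(trimethylsilyl)phenoxide | [Li+].[O-]c1cc(OCc2ccccc2)cc(OCc2ccccc2)c1[Si](C)(C)C | intermediate
10 | [3,5-bis(benzyloxy)-2-(trimethylsilyl)phenoxy]tri(propan-2-yl)silane | CC(C)[Si](Oc1cc(OCc2ccccc2)cc(OCc2ccccc2)c1[Si](C)(C)C)(C(C)C)C(C)C | intermediate
11 | {2,6-bis(benzyloxy)-3-(trimethylsilyl)-4-[tri(propan-2-yl)silyloxy]phenyl}lithium | CC(C)[Si](Oc1cc(OCc2ccccc2)c([Li])c(OCc2ccccc2)c1[Si](C)(C)C)(C(C)C)C(C)C | intermediate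
12 | {2,6-bis(benzyloxy)-3-(trimethylsilyl)-4-[tri(propan-2-yl)silyloxy]phenyl}zinc chloride | CC(C)[Si](Oc1cc(OCc2ccccc2)c([Zn]Cl)c(OCc2ccccc2)c1[Si](C)(C)C)(C(C)C)C(C)C | intermediate
13 | 5-(benzyloxy)-2-[4-(benzyloxy)phenyl]-8-{2,6-bis(benzyloxy)-3-(trimethylsilyl)-4-[tri(propan-2-yl)silyloxy]phenyl}-7-methoxy-4H-chromen-4-one (racemic axis) | COc1cc(OCc2ccccc2)c2c(=O)cc(-c3ccc(OCc4ccccc4)cc3)oc2c1-c1c(OCc2ccccc2)cc(O[Si](C(C)C)(C(C)C)C(C)C)c([Si](C)(C)C)c1OCc1ccccc1 | intermediate
14 | 5-(benzyloxy)-2-[4-(benzyloxy)phenyl]-8-[2,6-bis(benzyloxy)-4-hydroxy-3-(trimethylsilyl)phenyl]-7-methoxy-4H-chromen-4-one (racemic axis) | COc1cc(OCc2ccccc2)c2c(=O)cc(-c3ccc(OCc4ccccc4)cc3)oc2c1-c1c(OCc2ccccc2)cc(O)c([Si](C)(C)C)c1OCc1ccccc1 | intermediate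
15 | 3,5-bis(benzyloxy)-4-{5-(benzyloxy)-2-[4-(benzyloxy)phenyl]-7-methoxy-4-oxo-4H-chromen-8-yl}-2-(trimethylsilyl)phenyl trifluoromethanesulfonate (racemic axis) | COc1cc(OCc2ccccc2)c2c(=O)cc(-c3ccc(OCc4ccccc4)cc3)oc2c1-c1c(OCc2ccccc2)cc(OS(=O)(=O)C(F)(F)F)c([Si](C)(C)C)c1OCc1ccccc1 | intermediate
16 | propiolic acid | C#CC(=O)O | starting material
17 | 1-(benzyloxy)-4-iodobenzene | Ic1ccc(OCc2ccccc2)cc1 | starting material
18 | 3-[4-(benzyloxy)phenyl]prop-2-ynoic acid | OC(=O)C#Cc1ccc(OCc2ccccc2)cc1 | intermediate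
19 | C4a–C8a aryne: 5-(benzyloxy)-2-[4-(benzyloxy)phenyl]-8-[2,6-bis(benzyloxy)-3,4-didehydrophenyl]-7-methoxy-4H-chromen-4-one | COc1cc(OCc2ccccc2)c2c(=O)cc(-c3ccc(OCc4ccccc4)cc3)oc2c1C1=C(OCc2ccccc2)C#CC=C1OCc1ccccc1 | intermediate
20 | cesium 3,5-bis(benzyloxy)-4-{5-(benzyloxy)-2-[4-(benzyloxy)phenyl]-7-methoxy-4-oxo-4H-chromen-8-yl}-2-{3-[4-(benzyloxy)phenyl]prop-2-ynoyl}phenoxide | [Cs+].COc1cc(OCc2ccccc2)c2c(=O)cc(-c3ccc(OCc4ccccc4)cc3)oc2c1-c1c(OCc2ccccc2)cc([O-])c(C(=O)C#Cc2ccc(OCc3ccccc3)cc2)c1OCc1ccccc1 | intermediate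
21 | penta-O-benzyl-7'-O-methylagathisflavone (racemic axis) | COc1cc(OCc2ccccc2)c2c(=O)cc(-c3ccc(OCc4ccccc4)cc3)oc2c1-c1c(OCc2ccccc2)cc2oc(-c3ccc(OCc4ccccc4)cc3)cc(=O)c2c1OCc1ccccc1 | intermediate
22 | 7'-O-methylagathisflavone (axis not controlled) | COc1cc(O)c2c(=O)cc(-c3ccc(O)cc3)oc2c1-c1c(O)cc2oc(-c3ccc(O)cc3)cc(=O)c2c1O | target

Total step count: 11. Longest linear sequence: 8 steps (steps 1, 2, 3, 6, 7, 8, 10, 11, from apigenin).

Steps most likely to fail

Step 10. The aryl anion formed after carboxylate addition may be protonated before it reaches the ester carbonyl, which would stop at the O-aryl ester. The cesium propiolate may also decarboxylate at 125 °C, or the aryne may be consumed by other nucleophiles. The fallback sets out from 14 and abandons the aryne. Ipso-iododesilylation (NIS, MeCN, 0 °C) should replace the trimethylsilyl group and give the ortho-iodophenol 5-(benzyloxy)-2-[4-(benzyloxy)phenyl]-8-[2,6-bis(benzyloxy)-4-hydroxy-3-iodophenyl]-7-methoxy-4H-chromen-4-one F1. A palladium-catalysed carbonylative Sonogashira coupling and cyclisation with purchased 1-(benzyloxy)-4-ethynylbenzene (PdCl2(PPh3)2, CO, Et2NH, 80–120 °C) should then put the carbonyl on the iodinated carbon (C4a) and close the pyranone through the phenol oxygen (C8a). The fallback comes back to the route at 21.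

Step 6. Ring lithiation may be incomplete or diverted by benzylic deprotonation, and transmetalation and reductive elimination at the tetra-ortho-substituted axis may be slow enough for the arylzinc to be protonated or homocoupled. The fallback sets out from 10 and 4 and reverses the polarity of the union. The aryllithium 11 is quenched with I2 at −78 °C to give [3,5-bis(benzyloxy)-4-iodo-2-(trimethylsilyl)phenoxy]tri(propan-2-yl)silane F2. Iodide 4 is converted by Miyaura borylation (B2pin2, Pd(dppf)Cl2, KOAc, dioxane, 90 °C) into 5-(benzyloxy)-2-[4-(benzyloxy)phenyl]-7-methoxy-8-(4,4,5,5-tetramethyl-1,3,2-dioxaborolan-2-yl)-4H-chromen-4-one F3. A Suzuki–Miyaura coupling of the two (Pd(OAc)2, SPhos, K3PO4, toluene/H2O, 100 °C) comes back to the route at 13.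

Step 1. Methylation may run on to O4' before all of the apigenin has reacted, leaving a mixture of mono- and dimethyl ethers that is tedious to separate. The fallback sets out from 1 and replaces reactivity control by protecting-group control. Peracetylation (Ac2O, pyridine) gives 5,7,4'-tri-O-acetylapigenin F4. The most labile ester, the 7-O-acetate, is then removed selectively (PhSH, imidazole, NMP, 0 °C) to give 5,4'-di-O-acetylapigenin F5. Mitsunobu methylation of the free 7-OH (MeOH, PPh3, DIAD, THF) gives 5,4'-di-O-acetyl-7-O-methylapigenin F6, and methanolysis of the two acetates (K2CO3, MeOH) comes back to the route at 2.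

Further compounds
F1 | step 10 | 5-(benzyloxy)-2-[4-(benzyloxy)phenyl]-8-[2,6-bis(benzyloxy)-4-hydroxy-3-iodophenyl]-7-methoxy-4H-chromen-4-one | COc1cc(OCc2ccccc2)c2c(=O)cc(-c3ccc(OCc4ccccc4)cc3)oc2c1-c1c(OCc2ccccc2)cc(O)c(I)c1OCc1ccccc1
F2 | step 6 | [3,5-bis(benzyloxy)-4-iodo-2-(trimethylsilyl)phenoxy]tri(propan-2-yl)silane | CC(C)[Si](Oc1cc(OCc2ccccc2)c(I)c(OCc2ccccc2)c1[Si](C)(C)C)(C(C)C)C(C)C
F3 | step 6 | 5-(benzyloxy)-2-[4-(benzyloxy)phenyl]-7-methoxy-8-(4,4,5,5-tetramethyl-1,3,2-dioxaborolan-2-yl)-4H-chromen-4-one | COc1cc(OCc2ccccc2)c2c(=O)cc(-c3ccc(OCc4ccccc4)cc3)oc2c1B1OC(C)(C)C(C)(C)O1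
F4 | step 1 | 5,7,4'-tri-O-acetylapigenin | CC(=O)Oc1ccc(-c2cc(=O)c3c(OC(C)=O)cc(OC(C)=O)cc3o2)cc1
F5 | step 1 | 5,4'-di-O-acetylapigenin | CC(=O)Oc1ccc(-c2cc(=O)c3c(OC(C)=O)cc(O)cc3o2)cc1
F6 | step 1 | 5,4'-di-O-acetyl-7-O-methylapigenin | COc1cc(OC(C)=O)c2c(=O)cc(-c3ccc(OC(C)=O)cc3)oc2c1
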